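**Retrosynthetic overview**
1. Target 18 ⇐ 1,2-reduction of enal 17. Enal 17 ⇐ C(sp3)–C(sp2) bond between the CH2CH2 tether and the E-alkenyl carbon, made by nickel-electrocatalytic decarboxylative alkenylation of enal acid 15 with alkenyl iodide 5 (fragment union, no protecting groups).
2. 15 ⇐ E-selective Wittig reaction of lactol 14 with formyl ylide acid 8, which is made from (3-carboxypropyl)triphenylphosphonium bromide.
3. 14 ⇐ 2-deoxy-D-ribose. Its C3 becomes the butenolide stereocentre, and the butenolide is built on the cis-3,4-diol of methyl pyranoside 10 by a new oxidative annulation with Ph3P=C=C=O.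
4. 5 ⇐ dihydro-β-ionone via terminal alkyne 3 and zirconium-catalysed carboalumination/iodination, which sets the E-trisubstituted alkene.
5. Ring order: the cyclohexene is bought; the pyranoside is a temporary ring (step 4); the butenolide is closed in step 5; the pyran is opened in steps 6–7.

Assumption: 9 is drawn in its open-chain form and 14 as the cyclic hemiacetal (anomer mixture); 8 is drawn neutral but may be handled as its inner salt.

**Step 1**
Reactants: 1 dihydro-β-ionone
Product: 3 2-(but-3-yn-1-yl)-1,3,3-trimethylcyclohex-1-ene, via enol phosphate 2 (not isolated)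
Conditions: LiN(iPr)2, THF, −78 °C; ClP(O)(OEt)2, −78 °C → rt; LiN(iPr)2 (2.3 equiv), −78 °C → rt
Reagents that add atoms: none
Why: Kinetic deprotonation on the methyl side and O-phosphorylation give the terminal enol phosphate, which loses diethyl phosphate by base-induced β-elimination to the alkyne (Negishi methyl ketone to alkyne conversion) without touching the tetrasubstituted ring alkene.

**Step 2**
Reactants: 3 2-(but-3-yn-1-yl)-1,3,3-trimethylcyclohex-1-ene
Product: 5 2-[(3E)-4-iodo-3-methylbut-3-en-1-yl]-1,3,3-trimethylcyclohex-1-ene, via alkenylalane 4 (not isolated)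
Conditions: Me3Al (2 equiv), Cp2ZrCl2 (0.25 equiv), CH2Cl2, rt; then I2, THF, −30 → 0 °C
Reagents that add atoms: trimethylaluminium, C[Al](C)C; iodine, [I][I]
Why: Zirconium-catalysed Negishi carboalumination adds methyl and aluminium syn across the terminal alkyne with methyl on the internal carbon, and iodinolysis of the carbon–aluminium bond with retention fixes the E alkenyl iodide.

**Step 3**
Reactants: 6 (3-carboxypropyl)triphenylphosphonium bromide
Product: 8 4-formyl-4-(triphenylphosphoranylidene)butanoic acid, via ylide carboxylate 7 (not isolated)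
Conditions: NaN(SiMe3)2 (2.1 equiv), THF, 0 °C; HCO2Et, 0 °C → rt; aq. HCl to pH 5
Reagents that add atoms: ethyl formate, CCOC=O
Why: The non-stabilised ylide carbon is acylated by ethyl formate and the expelled ethoxide removes the now acidic α-proton (classical formylation of a phosphorus ylide), giving the stabilised α-formyl ylide while the carboxylate is a spectator.

**Step 4**
Reactants: 9 2-deoxy-D-ribose
Product: 10 methyl 2-deoxy-β-D-erythro-pentopyranoside
Conditions: MeOH, HCl (1 %, from AcCl), 20 °C, 20 h; NaHCO3; crystallise from EtOAc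
Reagents that add atoms: methanol, CO
Why: Fischer glycosidation under thermodynamic control ties up C1 and O5 in the pyranoside and leaves only the cis-3,4-diol free; the bought stereocentres C3 (S) and C4 are untouched, and the temporary anomeric centre (β, axial OMe by the anomeric effect, isolated by crystallisation) is erased in step 6.

**Step 5**
Reactants: 10 methyl 2-deoxy-β-D-erythro-pentopyranoside
Product: 13 (6R,7aS)-6-methoxy-6,7-dihydro-4H-furo[3,2-c]pyran-2(7aH)-one, via ester ylide 11 (not isolated), via keto ylide 12 (not isolated)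
Conditions: Ph3P=C=C=O (1.05 equiv), THF, 60 °C; then Dess–Martin periodinane, NaHCO3, CH2Cl2, 0 → 40 °C
Reagents that add atoms: (triphenylphosphoranylidene)ketene, O=C=C=P(c1ccccc1)(c1ccccc1)c1ccccc1
Why: Proposed new method: one-pot oxidative butenolide annulation of a cis-1,2-diol, in which the more nucleophilic equatorial 3-OH adds to the cumulated ylide to give an ester-stabilised ylide that tolerates Dess–Martin oxidation of the neighbouring axial 4-OH, and the ketone so unveiled is trapped at once by intramolecular Wittig olefination to close the five-membered lactone, the C3 stereocentre being only O-acylated and therefore retained and no new stereocentre being formed; the closest known reaction types are the butenolide synthesis from pre-formed α-hydroxy ketones with Ph3P=C=C=O and tandem Dess–Martin oxidation/Wittig olefination with stabilised ylides.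

**Step 6**
Reactants: 13 (6R,7aS)-6-methoxy-6,7-dihydro-4H-furo[3,2-c]pyran-2(7aH)-one
Product: 14 (7aS)-6-hydroxy-6,7-dihydro-4H-furo[3,2-c]pyran-2(7aH)-one
Conditions: 0.5 M HCl, THF/H2O, 40 °C
Reagents that add atoms: water, O
Why: Acid hydrolysis of the 2-deoxyglycoside runs fast through the oxocarbenium ion under conditions that leave the butenolide and its γ-stereocentre untouched, unmasking the aldehyde (as its hemiacetal, anomer mixture of no consequence) and the primary alcohol.

**Step 7**
Reactants: 14 (7aS)-6-hydroxy-6,7-dihydro-4H-furo[3,2-c]pyran-2(7aH)-one; 8 4-formyl-4-(triphenylphosphoranylidene)butanoic acid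
Product: 15 (4E)-4-formyl-6-[(2S)-3-(hydroxymethyl)-5-oxo-2,5-dihydrofuran-2-yl]hex-4-enoic acid
Conditions: 8 (1.3 equiv), ClCH2CH2Cl, 70 °C
Reagents that add atoms: none
Why: Wittig olefination of the ring-opened hydroxy aldehyde with the stabilised α-alkyl formyl ylide is E-selective (formyl trans to the new β-substituent), needs no added base so the β-acyloxy aldehyde and the γ-stereocentre survive, and gives an α-branched enal that is a poor acceptor for oxa-Michael closure by the free alcohol.

**Step 8**
Reactants: 15 (4E)-4-formyl-6-[(2S)-3-(hydroxymethyl)-5-oxo-2,5-dihydrofuran-2-yl]hex-4-enoic acid; 5 2-[(3E)-4-iodo-3-methylbut-3-en-1-yl]-1,3,3-trimethylcyclohex-1-ene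
Product: 17 (2E,5E)-2-{2-[(2S)-3-(hydroxymethyl)-5-oxo-2,5-dihydrofuran-2-yl]ethylidene}-6-methyl-8-(2,6,6-trimethylcyclohex-1-en-1-yl)oct-5-enal, via N-hydroxyphthalimide ester 16 (not isolated)
Conditions: N-hydroxyphthalimide, iPrN=C=NiPr, DMF, rt; then 5 (1.5 equiv), NiCl2·6H2O (20 mol %), 2,2′-bipyridine (20 mol %), AgNO3 (30 mol %), Mg anode, carbon cathode, undivided cell, constant current (2.5 F/mol), DMF, rt
Reagents that add atoms: none
Why: Nickel-electrocatalytic decarboxylative alkenylation (reductive coupling of a redox-active ester with an alkenyl iodide), in which cathodic single-electron reduction of the ester releases CO2 and a primary radical that is captured by the divalent alkenylnickel species formed from zerovalent nickel and 5, and reductive elimination from trivalent nickel forges the C(sp3)–C(sp2) bond with retention of both alkene geometries, the radical being of the 3-substituted but-3-enyl type for which ring closure onto the fully substituted alkene carbon is slow.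

**Step 9**
Reactants: 17 (2E,5E)-2-{2-[(2S)-3-(hydroxymethyl)-5-oxo-2,5-dihydrofuran-2-yl]ethylidene}-6-methyl-8-(2,6,6-trimethylcyclohex-1-en-1-yl)oct-5-enal
Product: 18 (5S)-4-(hydroxymethyl)-5-[(2E,6E)-3-(hydroxymethyl)-7-methyl-9-(2,6,6-trimethylcyclohex-1-en-1-yl)nona-2,6-dien-1-yl]furan-2(5H)-one
Conditions: NaBH4, CeCl3·7H2O, MeOH, −40 °C
Reagents that add atoms: none
Why: Luche reduction converts the enal 1,2-selectively into the primary allylic alcohol without touching the butenolide, the alkenes or the stereocentre.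

**Compound list**
1 | dihydro-β-ionone, 4-(2,6,6-trimethylcyclohex-1-en-1-yl)butan-2-one | CC(=O)CCC1=C(C)CCCC1(C)C | starting material
2 | diethyl 4-(2,6,6-trimethylcyclohex-1-en-1-yl)but-1-en-2-yl phosphate | C=C(CCC1=C(C)CCCC1(C)C)OP(=O)(OCC)OCC | intermediate
3 | 2-(but-3-yn-1-yl)-1,3,3-trimethylcyclohex-1-ene | C#CCCC1=C(C)CCCC1(C)C | intermediate
4 | dimethyl[(1E)-2-methyl-4-(2,6,6-trimethylcyclohex-1-en-1-yl)but-1-en-1-yl]alane | C[Al](C)/C=C(\C)CCC1=C(C)CCCC1(C)C | intermediate
5 | 2-[(3E)-4-iodo-3-methylbut-3-en-1-yl]-1,3,3-trimethylcyclohex-1-ene | I/C=C(\C)CCC1=C(C)CCCC1(C)C | intermediate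
6 | (3-carboxypropyl)triphenylphosphonium bromide | OC(=O)CCC[P+](c1ccccc1)(c1ccccc1)c1ccccc1.[Br-] | starting material
7 | sodium 4-(triphenylphosphoranylidene)butanoate | [Na+].[O-]C(=O)CCC=P(c1ccccc1)(c1ccccc1)c1ccccc1 | intermediate
8 | 4-formyl-4-(triphenylphosphoranylidene)butanoic acid | O=CC(CCC(=O)O)=P(c1ccccc1)(c1ccccc1)c1ccccc1 | intermediate
9 | 2-deoxy-D-ribose, (3S,4R)-3,4,5-trihydroxypentanal | O=CC[C@H](O)[C@H](O)CO | starting material
10 | methyl 2-deoxy-β-D-erythro-pentopyranoside, (2R,4S,5R)-2-methoxyoxane-4,5-diol | CO[C@H]1C[C@H](O)[C@H](O)CO1 | intermediate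
11 | methyl 2-deoxy-3-O-[(triphenylphosphoranylidene)acetyl]-β-D-erythro-pentopyranoside | CO[C@H]1C[C@H](OC(=O)C=P(c2ccccc2)(c2ccccc2)c2ccccc2)[C@H](O)CO1 | intermediate
12 | methyl 2-deoxy-3-O-[(triphenylphosphoranylidene)acetyl]-β-D-glycero-pentopyranosid-4-ulose | CO[C@H]1C[C@H](OC(=O)C=P(c2ccccc2)(c2ccccc2)c2ccccc2)C(=O)CO1 | intermediate
13 | (6R,7aS)-6-methoxy-6,7-dihydro-4H-furo[3,2-c]pyran-2(7aH)-one | CO[C@H]1C[C@@H]2OC(=O)C=C2CO1 | intermediate
14 | (7aS)-6-hydroxy-6,7-dihydro-4H-furo[3,2-c]pyran-2(7aH)-one (hemiacetal of (S)-2-[3-(hydroxymethyl)-5-oxo-2,5-dihydrofuran-2-yl]acetaldehyde) | OC1C[C@@H]2OC(=O)C=C2CO1 | intermediate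
15 | (4E)-4-formyl-6-[(2S)-3-(hydroxymethyl)-5-oxo-2,5-dihydrofuran-2-yl]hex-4-enoic acid | O=C/C(CCC(=O)O)=C/C[C@@H]1OC(=O)C=C1CO | intermediate
16 | 1,3-dioxoisoindolin-2-yl (4E)-4-formyl-6-[(2S)-3-(hydroxymethyl)-5-oxo-2,5-dihydrofuran-2-yl]hex-4-enoate | O=C/C(CCC(=O)ON1C(=O)c2ccccc2C1=O)=C/C[C@@H]1OC(=O)C=C1CO | intermediate
17 | (2E,5E)-2-{2-[(2S)-3-(hydroxymethyl)-5-oxo-2,5-dihydrofuran-2-yl]ethylidene}-6-methyl-8-(2,6,6-trimethylcyclohex-1-en-1-yl)oct-5-enal | O=C/C(CC/C=C(\C)CCC1=C(C)CCCC1(C)C)=C/C[C@@H]1OC(=O)C=C1CO | intermediate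
18 | (5S)-4-(hydroxymethyl)-5-[(2E,6E)-3-(hydroxymethyl)-7-methyl-9-(2,6,6-trimethylcyclohex-1-en-1-yl)nona-2,6-dien-1-yl]furan-2(5H)-one | CC1=C(CC/C(C)=C/CC/C(=C\C[C@@H]2OC(=O)C=C2CO)CO)C(C)(C)CCC1 | target

**Total step count:** 9. **Longest linear sequence:** 6 (steps 4, 5, 6, 7, 8, 9 from 2-deoxy-D-ribose).

**Steps most likely to fail**

Step 5 (the proposed new annulation). It can fail through acylation at O4 instead of O3, double acylation, or loss of the ylide to the oxidant. The fallback uses known chemistry, sets out from 10 and comes back at 13. Organotin-catalysed regioselective monoacylation of the cis-diol (Me2SnCl2 5 mol %, K2CO3, chloroacetyl chloride, THF) gives methyl 3-O-(chloroacetyl)-2-deoxy-β-D-erythro-pentopyranoside F1. Dess–Martin oxidation gives methyl 3-O-(chloroacetyl)-2-deoxy-β-D-glycero-pentopyranosid-4-ulose F2. PPh3 with catalytic NaI in MeCN gives the (acyloxymethyl)triphenylphosphonium chloride F3. Et3N then generates ylide 12, which closes to 13; this is the classical α-(haloacetoxy) ketone route to butenolides.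

Step 7 (Wittig reaction on the lactol with the acid-bearing ylide). The free aldehyde is present only in low concentration, 8 can sit as an unreactive inner salt, and prolonged heating invites β-elimination of the lactone oxygen. The fallback sets out from 14 and comes back at 15, using a neutral, more soluble ylide and a later acid unmasking. tert-Butyl 4-bromobutanoate and PPh3 give [4-(tert-butoxy)-4-oxobutyl]triphenylphosphonium bromide F4. NaN(SiMe3)2 then HCO2Et give tert-butyl 4-formyl-4-(triphenylphosphoranylidene)butanoate F5. Wittig reaction with 14 in CH2Cl2 at 40 °C gives tert-butyl (4E)-4-formyl-6-[(2S)-3-(hydroxymethyl)-5-oxo-2,5-dihydrofuran-2-yl]hex-4-enoate F6, and CF3CO2H in CH2Cl2 releases 15.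

Step 8 (electrochemical union). Risks are cathodic reduction of the enal once the ester is consumed, ester formation between the activated acid and the free primary alcohol, and 1,5-hydrogen shift of the radical from the cis allylic CH2. The fallback sets out from 15 and 5 and comes back at 17, replacing the electroreductive coupling by a thermal nickel-catalysed decarboxylative alkenylation with a preformed organozinc. Ester 16 is isolated. Iodide 5 is converted with tert-butyllithium (Et2O, −78 °C) into (1E)-[2-methyl-4-(2,6,6-trimethylcyclohex-1-en-1-yl)but-1-en-1-yl]lithium F7 and with ZnCl2 into chloro[(1E)-2-methyl-4-(2,6,6-trimethylcyclohex-1-en-1-yl)but-1-en-1-yl]zinc F8. F8 (3 equiv) is coupled with 16 using Ni(acac)2 and 2,2′-bipyridine in THF/DMF at rt to give 17.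

**Further compounds**
F1 | step 5 | methyl 3-O-(chloroacetyl)-2-deoxy-β-D-erythro-pentopyranoside | CO[C@H]1C[C@H](OC(=O)CCl)[C@H](O)CO1
F2 | step 5 | methyl 3-O-(chloroacetyl)-2-deoxy-β-D-glycero-pentopyranosid-4-ulose | CO[C@H]1C[C@H](OC(=O)CCl)C(=O)CO1
F3 | step 5 | {2-[(methyl 2-deoxy-β-D-glycero-pentopyranosid-4-ulos-3-yl)oxy]-2-oxoethyl}triphenylphosphonium chloride | CO[C@H]1C[C@H](OC(=O)C[P+](c2ccccc2)(c2ccccc2)c2ccccc2)C(=O)CO1.[Cl-]
F4 | step 7 | [4-(tert-butoxy)-4-oxobutyl]triphenylphosphonium bromide | CC(C)(C)OC(=O)CCC[P+](c1ccccc1)(c1ccccc1)c1ccccc1.[Br-]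
F5 | step 7 | tert-butyl 4-formyl-4-(triphenylphosphoranylidene)butanoate | CC(C)(C)OC(=O)CCC(C=O)=P(c1ccccc1)(c1ccccc1)c1ccccc1
F6 | step 7 | tert-butyl (4E)-4-formyl-6-[(2S)-3-(hydroxymethyl)-5-oxo-2,5-dihydrofuran-2-yl]hex-4-enoate | O=C/C(CCC(=O)OC(C)(C)C)=C/C[C@@H]1OC(=O)C=C1CO
F7 | step 8 | (1E)-[2-methyl-4-(2,6,6-trimethylcyclohex-1-en-1-yl)but-1-en-1-yl]lithium | [Li]/C=C(\C)CCC1=C(C)CCCC1(C)C
F8 | step 8 | chloro[(1E)-2-methyl-4-(2,6,6-trimethylcyclohex-1-en-1-yl)but-1-en-1-yl]zinc | Cl[Zn]/C=C(\C)CCC1=C(C)CCCC1(C)C
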